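**Strategy.** Kazinol C is cut at two aryl–allyl bonds: C5–C(CH3)2 of the 1,1-dimethylallyl group on resorcinol ring A and C3′–CH2 of the prenyl group on catechol ring B. Both carbons lie ortho to a phenolic oxygen (O4 and O4′), so each group can be delivered from that oxygen with allylic inversion. Bis-ether 25, a 1,3-diarylpropane with an O-prenyl ether on ring A, an O-(1,1-dimethylallyl) ether on ring B, the C2′ prenyl group and two MOM ethers, is heated once; two ortho-Claisen shifts then complete the carbon skeleton (27), and mild acid frees the phenols.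

Key step: step 15

Remark: locants used throughout are ring A (resorcinol ring) C1 = tether carbon, O2, O4, C5, and ring B (catechol ring) C1′ = tether carbon, C2′/C3′ prenyl carbons, O4′, O5′; the target has no stereocentre and no stereogenic double bond, so no stereocontrol is required.

**Ring A fragment**

Step 1
Reactants: 1 2,4-dihydroxybenzaldehyde; 2 1-bromo-3-methylbut-2-ene
Product: 3 2-hydroxy-4-(3-methylbut-2-enyloxy)benzaldehyde
Conditions: K2CO3 (1.0 equiv), acetone, rt
Reagents that add atoms: none
Why: Williamson etherification in which the free, more acidic 4-OH reacts while the 2-OH stays hydrogen-bonded to the aldehyde, so one equivalent of bromide should alkylate O4 only.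

Step 2
Reactants: 3 2-hydroxy-4-(3-methylbut-2-enyloxy)benzaldehyde
Product: 4 2-(methoxymethoxy)-4-(3-methylbut-2-enyloxy)benzaldehyde
Conditions: MOMCl, i-Pr2NEt, CH2Cl2, 0 °C → rt
Reagents that add atoms: chloromethyl methyl ether, COCCl
Why: MOM ether formation (O-alkylation by an α-chloro ether) masks the chelated phenol as an acetal that is stable to hydride, carbanions, magnesium and hot amine.

Step 3
Reactants: 4 2-(methoxymethoxy)-4-(3-methylbut-2-enyloxy)benzaldehyde
Product: 5 [2-(methoxymethoxy)-4-(3-methylbut-2-enyloxy)phenyl]methanol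
Conditions: NaBH4, MeOH, 0 °C
Reagents that add atoms: none
Why: Borohydride reduction of an aryl aldehyde to the benzylic alcohol, which leaves the allylic ether and the acetal untouched.

Step 4
Reactants: 5 [2-(methoxymethoxy)-4-(3-methylbut-2-enyloxy)phenyl]methanol
Product: 7 1-(chloromethyl)-2-(methoxymethoxy)-4-(3-methylbut-2-enyloxy)benzene, via benzylic mesylate 6 (not isolated)
Conditions: MsCl, Et3N, THF, 0 °C; then LiCl, DMF, rt; crude chloride used at once
Reagents that add atoms: lithium chloride, [Li+].[Cl-]
Why: Mesylation followed by chloride displacement under buffered, non-acidic conditions should give the electron-rich benzylic chloride, which is not stored because 2,4-dialkoxybenzyl halides ionise easily.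

Step 5
Reactants: 7 1-(chloromethyl)-2-(methoxymethoxy)-4-(3-methylbut-2-enyloxy)benzene; 8 bis(phenylsulfonyl)methane
Product: 10 1-[2,2-bis(phenylsulfonyl)ethyl]-2-(methoxymethoxy)-4-(3-methylbut-2-enyloxy)benzene, via sodium bis(phenylsulfonyl)methanide 9 (not isolated)
Conditions: 8 (2.2 equiv), NaH (2.0 equiv), DMF, 0 °C; then 7, 0 °C → rt
Reagents that add atoms: none
Why: C-alkylation of a doubly sulfonyl-stabilised carbanion by a reactive benzylic chloride, where the excess of the more acidic parent bis-sulfone should hold the reaction at mono-alkylation.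

**Ring B fragment**

Step 6
Reactants: 11 6-bromoveratraldehyde (2-bromo-4,5-dimethoxybenzaldehyde)
Product: 12 2-bromo-4,5-dihydroxybenzaldehyde
Conditions: BBr3 (3 equiv), CH2Cl2, −78 °C → rt; H2O
Reagents that add atoms: none
Why: Lewis-acid cleavage of both aryl methyl ethers, placed first so that no prenyl group or acetal is exposed to BBr3.

Step 7
Reactants: 12 2-bromo-4,5-dihydroxybenzaldehyde
Product: 14 2-bromo-4-hydroxy-5-(methoxymethoxy)benzaldehyde, via disodium catecholate 13 (not isolated)
Conditions: NaH (2.2 equiv), DMF, 0 °C, argon; then MOMCl (1.0 equiv), −20 → 0 °C; aq. NH4Cl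
Reagents that add atoms: chloromethyl methyl ether, COCCl
Why: Regioselective O-alkylation of a catecholate dianion, in which the O4 phenoxide is delocalised into the para aldehyde so the more basic O5 phenoxide should take the single equivalent of MOMCl and leave the O4 phenol free.

Step 8
Reactants: 14 2-bromo-4-hydroxy-5-(methoxymethoxy)benzaldehyde; 15 tributyl(3-methylbut-2-enyl)stannane
Product: 16 4-hydroxy-5-(methoxymethoxy)-2-(3-methylbut-2-enyl)benzaldehyde
Conditions: Pd(PPh3)4 (5 mol%), DMF (degassed), 90 °C; aq. KF work-up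
Reagents that add atoms: none
Why: Stille cross-coupling at the bromide activated by the ortho aldehyde, where reductive elimination through the unhindered primary carbon of the prenyl–palladium species should give the linear prenyl arene and the neutral conditions tolerate aldehyde and phenol.

Step 9
Reactants: 16 4-hydroxy-5-(methoxymethoxy)-2-(3-methylbut-2-enyl)benzaldehyde; 17 3-chloro-3-methylbut-1-yne
Product: 18 5-(methoxymethoxy)-4-(2-methylbut-3-yn-2-yloxy)-2-(3-methylbut-2-enyl)benzaldehyde
Conditions: DBU, CuCl2·2H2O (1 mol%), MeCN, 0 °C → rt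
Reagents that add atoms: none
Why: Copper-catalysed propargylic etherification of a phenol with a tertiary propargylic chloride, which works best on an acidic para-formyl phenol such as 16 and is therefore placed at the aldehyde stage.

Step 10
Reactants: 18 5-(methoxymethoxy)-4-(2-methylbut-3-yn-2-yloxy)-2-(3-methylbut-2-enyl)benzaldehyde
Product: 19 [5-(methoxymethoxy)-4-(2-methylbut-3-yn-2-yloxy)-2-(3-methylbut-2-enyl)phenyl]methanol
Conditions: NaBH4, MeOH, 0 °C
Reagents that add atoms: none
Why: Borohydride reduction of the aldehyde, to which the alkyne, the alkene and both ethers are inert.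

Step 11
Reactants: 19 [5-(methoxymethoxy)-4-(2-methylbut-3-yn-2-yloxy)-2-(3-methylbut-2-enyl)phenyl]methanol
Product: 21 1-(chloromethyl)-5-(methoxymethoxy)-4-(2-methylbut-3-yn-2-yloxy)-2-(3-methylbut-2-enyl)benzene, via benzylic mesylate 20 (not isolated)
Conditions: MsCl, Et3N, THF, 0 °C; then LiCl, DMF, rt
Reagents that add atoms: lithium chloride, [Li+].[Cl-]
Why: Mesylation and chloride displacement under buffered conditions, which avoid the benzylic cation that could be trapped by the ortho prenyl alkene.

**Union and end game**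

Step 12
Reactants: 10 1-[2,2-bis(phenylsulfonyl)ethyl]-2-(methoxymethoxy)-4-(3-methylbut-2-enyloxy)benzene; 21 1-(chloromethyl)-5-(methoxymethoxy)-4-(2-methylbut-3-yn-2-yloxy)-2-(3-methylbut-2-enyl)benzene
Product: 23 1-[2-(methoxymethoxy)-4-(3-methylbut-2-enyloxy)phenyl]-3-[5-(methoxymethoxy)-4-(2-methylbut-3-yn-2-yloxy)-2-(3-methylbut-2-enyl)phenyl]-2,2-bis(phenylsulfonyl)propane, via sodium carbanion 22 (not isolated)
Conditions: 10, NaH (1.0 equiv), DMF, 0 °C → rt; then 21, n-Bu4NI (10 mol%), rt → 60 °C
Reagents that add atoms: none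
Why: Second C-alkylation of the bis-sulfone carbanion joins the two benzylic carbons through the linchpin carbon, and this stabilised carbanion is too weak a base to deprotonate the terminal alkyne.

Step 13
Reactants: 23 the 2,2-bis(phenylsulfonyl)-1,3-diarylpropane
Product: 24 1-[2-(methoxymethoxy)-4-(3-methylbut-2-enyloxy)phenyl]-3-[5-(methoxymethoxy)-4-(2-methylbut-3-yn-2-yloxy)-2-(3-methylbut-2-enyl)phenyl]propane
Conditions: Mg turnings (excess, I2-activated), MeOH–THF, rt → 50 °C
Reagents that add atoms: none
Why: Reductive desulfonylation by electron transfer from magnesium in methanol removes both phenylsulfonyl groups as sulfinate and should leave isolated alkenes, the alkyne, aryl ethers and acetals alone.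

Step 14
Reactants: 24 the 1,3-diarylpropane aryl propargyl ether
Product: 25 1-[2-(methoxymethoxy)-4-(3-methylbut-2-enyloxy)phenyl]-3-[5-(methoxymethoxy)-4-(2-methylbut-3-en-2-yloxy)-2-(3-methylbut-2-enyl)phenyl]propane
Conditions: H2 (1 atm), Pd/CaCO3 poisoned with Pb(OAc)2, quinoline, EtOAc, rt, stopped at one equivalent of H2
Reagents that add atoms: none
Why: Lindlar semihydrogenation of the terminal alkyne to the vinyl group, with a poisoned catalyst that does not reduce trisubstituted prenyl alkenes; the acid- and heat-sensitive tertiary allyl ether is thus made only one step before it is used.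

Step 15
Reactants: 25 the bis-ether (ring A O-prenyl, ring B O-1,1-dimethylallyl)
Product: 27 kazinol C bis(methoxymethyl) ether, 1-[4-hydroxy-2-(methoxymethoxy)-5-(2-methylbut-3-en-2-yl)phenyl]-3-[4-hydroxy-5-(methoxymethoxy)-2,3-bis(3-methylbut-2-enyl)phenyl]propane, via ring B rearranged phenol 26 (not isolated)
Conditions: PhNEt2 (degassed), argon, sealed vessel, 120 °C, then 190 °C
Reagents that add atoms: none
Why: Two aromatic Claisen ([3,3]-sigmatropic) rearrangements follow one another: near 120 °C the ring B aryl 1,1-dimethylallyl ether passes through a chair-like six-membered transition state, bonds its CH2 terminus to C3′ and, after enolisation of the ortho-dienone, gives phenol 26; near 190 °C the ring A prenyl ether shifts in the same way and bonds its tertiary terminus to C5. The closest known reactions are the thermal ortho-Claisen rearrangements of aryl prenyl ethers to 2-(1,1-dimethylallyl)phenols and of aryl 1,1-dimethylallyl ethers to 2-prenylphenols in N,N-dialkylaniline solvents. No ring is closed and no stereocentre is formed. Regioselectivity is needed only on ring A, where C3 sits between O2 and O4 and should not accept the quaternary carbon, so the shift is expected at C5; on ring B, C5′ carries the OMOM group and C3′ is the only free ortho carbon. Both para carbons (C1 and C1′) bear the tether, so a further Cope shift cannot end in a stable para product, and the basic solvent should suppress acid-catalysed addition of the new phenols to their ortho alkenes.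

Step 16
Reactants: 27 kazinol C bis(methoxymethyl) ether
Product: 28 kazinol C, 1-[2,4-dihydroxy-5-(2-methylbut-3-en-2-yl)phenyl]-3-[4,5-dihydroxy-2,3-bis(3-methylbut-2-enyl)phenyl]propane
Conditions: 3 M aq. HCl–MeOH (1:10), rt, argon
Reagents that add atoms: none
Why: Acid-catalysed acetal methanolysis releases both phenols, and dilute acid at room temperature under argon should be mild enough to avoid chroman formation from the ortho-prenyl phenol and oxidation of the catechol.

**Compound list**

1 | 2,4-dihydroxybenzaldehyde | O=Cc1ccc(O)cc1O | starting material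
2 | 1-bromo-3-methylbut-2-ene | CC(C)=CCBr | starting material
3 | 2-hydroxy-4-(3-methylbut-2-enyloxy)benzaldehyde | CC(C)=CCOc1ccc(C=O)c(O)c1 | intermediate
4 | 2-(methoxymethoxy)-4-(3-methylbut-2-enyloxy)benzaldehyde | CC(C)=CCOc1ccc(C=O)c(OCOC)c1 | intermediate
5 | [2-(methoxymethoxy)-4-(3-methylbut-2-enyloxy)phenyl]methanol | CC(C)=CCOc1ccc(CO)c(OCOC)c1 | intermediate
6 | [2-(methoxymethoxy)-4-(3-methylbut-2-enyloxy)phenyl]methyl methanesulfonate (formed in the flask) | CC(C)=CCOc1ccc(COS(C)(=O)=O)c(OCOC)c1 | intermediate
7 | 1-(chloromethyl)-2-(methoxymethoxy)-4-(3-methylbut-2-enyloxy)benzene | CC(C)=CCOc1ccc(CCl)c(OCOC)c1 | intermediate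
8 | bis(phenylsulfonyl)methane | O=S(=O)(CS(=O)(=O)c1ccccc1)c1ccccc1 | starting material
9 | sodium bis(phenylsulfonyl)methanide (formed in the flask) | [Na+].O=S(=O)([CH-]S(=O)(=O)c1ccccc1)c1ccccc1 | intermediate
10 | 1-[2,2-bis(phenylsulfonyl)ethyl]-2-(methoxymethoxy)-4-(3-methylbut-2-enyloxy)benzene | CC(C)=CCOc1ccc(CC(S(=O)(=O)c2ccccc2)S(=O)(=O)c2ccccc2)c(OCOC)c1 | intermediate
11 | 6-bromoveratraldehyde (2-bromo-4,5-dimethoxybenzaldehyde) | COc1cc(Br)c(C=O)cc1OC | starting material
12 | 2-bromo-4,5-dihydroxybenzaldehyde | O=Cc1cc(O)c(O)cc1Br | intermediate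
13 | disodium 4-bromo-5-formylbenzene-1,2-diolate (formed in the flask) | [Na+].[Na+].O=Cc1cc([O-])c([O-])cc1Br | intermediate
14 | 2-bromo-4-hydroxy-5-(methoxymethoxy)benzaldehyde | COCOc1cc(C=O)c(Br)cc1O | intermediate
15 | tributyl(3-methylbut-2-enyl)stannane | CCCC[Sn](CCCC)(CCCC)CC=C(C)C | starting material
16 | 4-hydroxy-5-(methoxymethoxy)-2-(3-methylbut-2-enyl)benzaldehyde | COCOc1cc(C=O)c(CC=C(C)C)cc1O | intermediate
17 | 3-chloro-3-methylbut-1-yne | C#CC(C)(C)Cl | starting material
18 | 5-(methoxymethoxy)-4-(2-methylbut-3-yn-2-yloxy)-2-(3-methylbut-2-enyl)benzaldehyde | COCOc1cc(C=O)c(CC=C(C)C)cc1OC(C)(C)C#C | intermediate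
19 | [5-(methoxymethoxy)-4-(2-methylbut-3-yn-2-yloxy)-2-(3-methylbut-2-enyl)phenyl]methanol | COCOc1cc(CO)c(CC=C(C)C)cc1OC(C)(C)C#C | intermediate
20 | [5-(methoxymethoxy)-4-(2-methylbut-3-yn-2-yloxy)-2-(3-methylbut-2-enyl)phenyl]methyl methanesulfonate (formed in the flask) | COCOc1cc(COS(C)(=O)=O)c(CC=C(C)C)cc1OC(C)(C)C#C | intermediate
21 | 1-(chloromethyl)-5-(methoxymethoxy)-4-(2-methylbut-3-yn-2-yloxy)-2-(3-methylbut-2-enyl)benzene | COCOc1cc(CCl)c(CC=C(C)C)cc1OC(C)(C)C#C | intermediate
22 | sodium 2-[2-(methoxymethoxy)-4-(3-methylbut-2-enyloxy)phenyl]-1,1-bis(phenylsulfonyl)ethan-1-ide (formed in the flask) | [Na+].CC(C)=CCOc1ccc(C[C-](S(=O)(=O)c2ccccc2)S(=O)(=O)c2ccccc2)c(OCOC)c1 | intermediate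
23 | 1-[2-(methoxymethoxy)-4-(3-methylbut-2-enyloxy)phenyl]-3-[5-(methoxymethoxy)-4-(2-methylbut-3-yn-2-yloxy)-2-(3-methylbut-2-enyl)phenyl]-2,2-bis(phenylsulfonyl)propane | CC(C)=CCOc1ccc(CC(Cc2cc(OCOC)c(OC(C)(C)C#C)cc2CC=C(C)C)(S(=O)(=O)c3ccccc3)S(=O)(=O)c3ccccc3)c(OCOC)c1 | intermediate
24 | 1-[2-(methoxymethoxy)-4-(3-methylbut-2-enyloxy)phenyl]-3-[5-(methoxymethoxy)-4-(2-methylbut-3-yn-2-yloxy)-2-(3-methylbut-2-enyl)phenyl]propane | CC(C)=CCOc1ccc(CCCc2cc(OCOC)c(OC(C)(C)C#C)cc2CC=C(C)C)c(OCOC)c1 | intermediate
25 | 1-[2-(methoxymethoxy)-4-(3-methylbut-2-enyloxy)phenyl]-3-[5-(methoxymethoxy)-4-(2-methylbut-3-en-2-yloxy)-2-(3-methylbut-2-enyl)phenyl]propane | CC(C)=CCOc1ccc(CCCc2cc(OCOC)c(OC(C)(C)C=C)cc2CC=C(C)C)c(OCOC)c1 | intermediate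
26 | 1-[2-(methoxymethoxy)-4-(3-methylbut-2-enyloxy)phenyl]-3-[4-hydroxy-5-(methoxymethoxy)-2,3-bis(3-methylbut-2-enyl)phenyl]propane (formed in the flask) | CC(C)=CCOc1ccc(CCCc2cc(OCOC)c(O)c(CC=C(C)C)c2CC=C(C)C)c(OCOC)c1 | intermediate
27 | kazinol C bis(methoxymethyl) ether (MOM on O2 and O5′) | C=CC(C)(C)c1cc(CCCc2cc(OCOC)c(O)c(CC=C(C)C)c2CC=C(C)C)c(OCOC)cc1O | intermediate
28 | kazinol C | C=CC(C)(C)c1cc(CCCc2cc(O)c(O)c(CC=C(C)C)c2CC=C(C)C)c(O)cc1O | target

**Step count and risk**

Total step count: 16. Longest linear sequence: 11 steps (from 11 through steps 6–11 and 12–16 to 28); the ring A branch is 5 steps before the union.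

Steps most likely to fail:

1. Step 15 (key step). At the temperature the ring A shift needs, the tertiary ether may lose isoprene, the 1,1-dimethylallyl phenol may isomerise by an abnormal Claisen path, or a new phenol may add to its ortho alkene. The fallback separates the two shifts and traps the phenols. Bis-ether 25 is heated at 120 °C in N,N-diethylaniline only until the ring B ether is consumed, and phenol 26 is isolated. Phenol 26 is then heated at 190 °C in N,N-diethylaniline containing acetic anhydride and NaOAc, so that the ring B phenol is acetylated at once and the ring A phenol as soon as it forms, giving kazinol C bis(methoxymethyl) ether diacetate F1. K2CO3 in methanol at room temperature removes both acetates and returns to 27.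

2. Step 7. Site selectivity in the alkylation of the dianion may erode (attack through O4 or double alkylation). The fallback uses the opposite, weak-base selectivity with a temporary group. From 12, allyl bromide with NaHCO3 and NaI in DMF at 40 °C alkylates the more acidic O4 phenol to give 4-(allyloxy)-2-bromo-5-hydroxybenzaldehyde F2. MOMCl with i-Pr2NEt then gives 4-(allyloxy)-2-bromo-5-(methoxymethoxy)benzaldehyde F3. Pd(PPh3)4 (catalytic) with morpholine in THF at room temperature removes the allyl group and returns to 14.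

3. Step 8. Allylic transposition at the prenyl–palladium stage (coupling through the tertiary terminus) or protodestannylation of the stannane by the acidic phenol may lower the amount of linear product. The fallback uses an allyl group, whose two termini are identical, and converts it afterwards. From 14, Stille coupling with allyltributylstannane (Pd(PPh3)4, DMF, 90 °C) gives 2-allyl-4-hydroxy-5-(methoxymethoxy)benzaldehyde F4. Cross-metathesis with excess 2-methylbut-2-ene and second-generation Grubbs catalyst RuCl2(=CHPh)(PCy3)(H2IMes) in CH2Cl2 at 40 °C then returns to 16.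

**Further compounds**

F1 | step 15 | kazinol C bis(methoxymethyl) ether diacetate (acetates on O4 and O4′) | C=CC(C)(C)c1cc(CCCc2cc(OCOC)c(OC(C)=O)c(CC=C(C)C)c2CC=C(C)C)c(OCOC)cc1OC(C)=O
F2 | step 7 | 4-(allyloxy)-2-bromo-5-hydroxybenzaldehyde | C=CCOc1cc(Br)c(C=O)cc1O
F3 | step 7 | 4-(allyloxy)-2-bromo-5-(methoxymethoxy)benzaldehyde | C=CCOc1cc(Br)c(C=O)cc1OCOC
F4 | step 8 | 2-allyl-4-hydroxy-5-(methoxymethoxy)benzaldehyde | C=CCc1cc(O)c(OCOC)cc1C=O
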